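**Strategy.** Along the chain C2–C3–C4–C5–C1′–C2′ the stereocentres C3, C5 and C2′ are 1,3,5-related, and C2′ is a tertiary carbinol. A bond drawn between lactone carbonyl C2 and C2′ folds this chain into a cyclohexanone, so everything rests on undoing that C2–C2′ bond by oxygen insertion. Precursor 12 is a cis-2,6-dimethylcyclohexanone: C2 is the ketone, C3 and quaternary C2′ are its α-carbons, C5 is the silyloxy-bearing C-4, and the protected C3′/C4′ arm sits on C2′. One peracid oxidation converts the all-carbon quaternary centre into the C2′–O stereocentre with retention and C2 into a carboxyl carbon. This gives oxepanone 14, which later contracts to the butanolide ring.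

Key step: step 7

Remarks on the chemistry (one line each)
- Numbering: the atom labels of the target (butanolide O1, C2–C5; side chain C1′–C4′) are used for all intermediates, and 1, 2, 9 and 20 are assumed to be purchased.
- Ring source: catalytic hydrogenation of a 1,4-benzoquinone stops at the hydroquinone, so the ring is taken from ketone 1 and both methyl groups are introduced by auxiliary-controlled alkylation.
- Symmetry: in trans ketone 8 the two ring branches at C-4 are identical, so C-4 is not a stereocentre; it becomes C5 (R) when one α-carbon is singled out in step 5.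
- Stability: 12 is the less stable C3 epimer, because no chair places the arm, the OTBS group and both methyl groups equatorial, so no enolising reagent is used between steps 5 and 8.

Step 1
Reactants: 1 4-(tert-butyldimethylsilyloxy)cyclohexanone; 2 SAMP
Product: 3 SAMP hydrazone of 1
Conditions: neat, 60 °C
Reagents that add atoms: none
Why: Condensation of a ketone with an N,N-dialkylhydrazine (hydrazone formation) runs under neutral conditions that leave the silyl ether untouched, and the C=N isomers formed are of no consequence.

Step 2
Reactants: 3 SAMP hydrazone of 1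
Product: 5 (2R)-2-methyl SAMP hydrazone as its C-4 epimer pair, via lithio azaenolate 4 (not isolated)
Conditions: LDA, THF, 0 °C; MeI, −95 °C → rt
Reagents that add atoms: iodomethane, CI
Why: In this SAMP/RAMP hydrazone α-alkylation the chelated lithio azaenolate is methylated on the face left open by the methoxymethylpyrrolidine, which should set the methyl-bearing carbon as R whichever α-carbon reacts, so the two C-4 epimers converge in step 3.

Step 3
Reactants: 5 (2R)-2-methyl SAMP hydrazone
Product: 7 (2R,6R)-2,6-dimethyl SAMP hydrazone, via lithio azaenolate 6 (not isolated)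
Conditions: LDA, THF, 0 °C; MeI, −95 °C → rt
Reagents that add atoms: iodomethane, CI
Why: In this second SAMP/RAMP alkylation LDA deprotonates the remaining CH2, and auxiliary control (R again) is reinforced by attack anti to the first methyl group, giving the trans array; a single stereochemical error ends in a separable cis diastereomer, not in the enantiomer.

Step 4
Reactants: 7 (2R,6R)-2,6-dimethyl SAMP hydrazone
Product: 8 (2R,6R)-4-(tert-butyldimethylsilyloxy)-2,6-dimethylcyclohexanone
Conditions: O3, CH2Cl2, −78 °C; N2 purge
Reagents that add atoms: ozone, [O-][O+]=O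
Why: Ozonolytic hydrazone cleavage is fast, cold and neutral, so the epimerisable trans-dimethyl ketone should be released without equilibration to the cis isomers.

Step 5
Reactants: 8 (2R,6R)-4-(tert-butyldimethylsilyloxy)-2,6-dimethylcyclohexanone; 9 benzyloxyacetaldehyde
Product: 11 aldol adduct (2S,4R,6R)-2-[(1R)-2-(benzyloxy)-1-hydroxyethyl]-4-(tert-butyldimethylsilyloxy)-2,6-dimethylcyclohexanone, via lithium enolate 10 (not isolated)
Conditions: LDA, THF, −78 °C; 9, −78 °C, 15 min; AcOH, −78 °C
Reagents that add atoms: none
Why: This is a kinetic enolisation followed by a lithium aldol addition: in the chair of 8 with equatorial OTBS only the α-carbon whose methyl is cis to OTBS bears an axial H, so LDA should give 10 and thereby fix the surviving C3 methyl trans to O5 (3R,5R); the aldehyde then adds anti to that pseudoaxial methyl (C2′) through a Zimmerman–Traxler chair with CH2OBn equatorial (C3′), and minor diastereomers are removed by chromatography.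

Step 6
Reactants: 11 aldol adduct
Product: 12 bis-silyl ketone (2S,4R,6R)-2-[(1R)-2-(benzyloxy)-1-(tert-butyldimethylsilyloxy)ethyl]-4-(tert-butyldimethylsilyloxy)-2,6-dimethylcyclohexanone
Conditions: TBSOTf, 2,6-lutidine, CH2Cl2, −78 → 0 °C
Reagents that add atoms: tert-butyldimethylsilyl triflate, CC(C)(C)[Si](C)(C)OS(=O)(=O)C(F)(F)F
Why: O-Silylation with a silyl triflate and a hindered pyridine caps a crowded aldol hydroxyl without base-induced retro-aldol cleavage, and using the same silyl group on O5 and O3′ makes any silyl shift in the aldolate of step 5 harmless.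

Step 7
Reactants: 12 bis-silyl ketone
Product: 14 oxepanone (3R,5R,7S)-7-[(1S)-2-(benzyloxy)-1-(tert-butyldimethylsilyloxy)ethyl]-5-(tert-butyldimethylsilyloxy)-3,7-dimethyloxepan-2-one, via Criegee adduct 13 (not isolated)
Conditions: mCPBA, NaHCO3, CH2Cl2, 0 °C → rt
Reagents that add atoms: 3-chloroperbenzoic acid, O=C(OO)c1cccc(Cl)c1
Why: The peracid adds to the C2 carbonyl to give Criegee adduct 13, in which the C2–C2′ bond aligns antiperiplanar to the O–O bond and C2′ shifts from carbon to oxygen as 3-chlorobenzoate leaves; this is the Baeyer–Villiger oxidation of an α,α-disubstituted cyclohexanone, a well-documented substrate class. The seven-membered ring arises by expansion of the carbocycle through this 1,2-shift and not by a cyclisation, and the shift makes the O–C2′ and C2(acyl)–O bonds while breaking C2–C2′. The carbinol stereocentre C2′ (S) is controlled by the concerted, suprafacial migration, which carries over the configuration of the quaternary carbon set in step 5 with retention. The step needs regioselectivity between the two α-carbons: fully substituted C2′ carries developing positive charge better than the CH(CH3) carbon C3, its departure relieves the crowding of 12, and a silyl ether rather than an electron-poor ester on O3′ keeps it a good migrating group. The step also needs C3 to stay intact, which solid NaHCO3 should secure by removing the acid that would catalyse enolisation, while the TBS ethers and the benzyl ether are inert to mCPBA.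

Step 8
Reactants: 14 oxepanone
Product: 17 dihydroxy butanolide (3R,5R)-5-[(2S,3S)-4-(benzyloxy)-2,3-dihydroxy-2-methylbutyl]-3-methyloxolan-2-one, via hydroxy oxepanone 15 (not isolated), via silyl butanolide 16 (not isolated)
Conditions: 48% aq HF, MeCN, 0 °C → rt
Reagents that add atoms: none
Why: Desilylation with HF frees O5, which attacks the ring carbonyl (5-exo-trig transacylation) and expels the tertiary C2′ oxygen, so the strained tertiary-alkyl ε-lactone gives way to the γ-lactone without touching any C–O bond at a stereocentre, and the acidic medium avoids enolate formation at C3.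

Step 9
Reactants: 17 dihydroxy butanolide
Product: 18 acetonide (3R,5R)-5-{[(4S,5S)-5-(benzyloxymethyl)-2,2,4-trimethyl-1,3-dioxolan-4-yl]methyl}-3-methyloxolan-2-one
Conditions: Me2C(OMe)2, PPTS (cat.), CH2Cl2, rt
Reagents that add atoms: 2,2-dimethoxypropane, COC(C)(C)OC
Why: Acid-catalysed transketalisation ties the vicinal C2′/C3′ diol into a five-membered dioxolane, so that O4′ will be the only free hydroxyl after the next step.

Step 10
Reactants: 18 acetonide
Product: 19 primary alcohol (3R,5R)-5-{[(4S,5S)-5-(hydroxymethyl)-2,2,4-trimethyl-1,3-dioxolan-4-yl]methyl}-3-methyloxolan-2-one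
Conditions: H2 (1 atm), 10% Pd/C, EtOAc, rt
Reagents that add atoms: none
Why: Catalytic hydrogenolysis removes the benzyl ether under neutral conditions that leave the lactone and the acetonide unchanged, and it is placed before the reducible coumarin is introduced.

Step 11
Reactants: 19 primary alcohol; 20 daphnetin
Product: 21 7-O-alkylated daphnetin acetonide
Conditions: PPh3, DIAD, THF, 0 °C → rt (20 in excess)
Reagents that add atoms: none
Why: In this Mitsunobu etherification the unhindered primary alcohol is activated as its oxyphosphonium salt and displaced by the 7-phenoxide, since 7-OH is conjugated with the pyranone carbonyl, more acidic and less flanked than 8-OH; excess 20 suppresses double alkylation and no stereocentre is involved.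

Step 12
Reactants: 21 7-O-alkylated daphnetin acetonide
Product: 23-free numbering is not needed here: 22 target CNP0130480.1
Conditions: AcOH/H2O 4:1, 40 °C
Reagents that add atoms: none
Why: Mild aqueous acid hydrolyses the dioxolane (acetal hydrolysis) and leaves the γ-lactone, the coumarin, the aryl ether and all four stereocentres untouched.

**Compound list**

| No. | Name | SMILES | Role |
|---|---|---|---|
| 1 | 4-(tert-butyldimethylsilyloxy)cyclohexanone | O=C1CCC(CC1)O[Si](C)(C)C(C)(C)C | starting material |
| 2 | SAMP, (2S)-2-(methoxymethyl)pyrrolidin-1-amine | COC[C@@H]1CCCN1N | starting material |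
| 3 | SAMP hydrazone of 1 | COC[C@@H]1CCCN1N=C1CCC(CC1)O[Si](C)(C)C(C)(C)C | intermediate |
| 4 | lithio azaenolate of 3 | COC[C@@H]1CCCN1N([Li])C1=CCC(CC1)O[Si](C)(C)C(C)(C)C | intermediate (not isolated) |
| 5 | (2R)-2-methyl SAMP hydrazone, C-4 epimer pair | COC[C@@H]1CCCN1N=C1CCC(C[C@H]1C)O[Si](C)(C)C(C)(C)C | intermediate |
| 6 | lithio azaenolate of 5 (C1=C6) | COC[C@@H]1CCCN1N([Li])C1=CCC(C[C@H]1C)O[Si](C)(C)C(C)(C)C | intermediate (not isolated) |
| 7 | (2R,6R)-2,6-dimethyl SAMP hydrazone | COC[C@@H]1CCCN1N=C1[C@H](C)CC(C[C@H]1C)O[Si](C)(C)C(C)(C)C | intermediate |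
| 8 | (2R,6R)-4-(tert-butyldimethylsilyloxy)-2,6-dimethylcyclohexanone (trans-dimethyl) | C[C@@H]1CC(C[C@@H](C)C1=O)O[Si](C)(C)C(C)(C)C | intermediate |
| 9 | benzyloxyacetaldehyde | O=CCOCc1ccccc1 | starting material |
| 10 | lithium (4R,6R)-4-(tert-butyldimethylsilyloxy)-2,6-dimethylcyclohex-1-en-1-olate | C[C@@H]1C[C@@H](O[Si](C)(C)C(C)(C)C)CC(C)=C1O[Li] | intermediate (not isolated) |
| 11 | aldol adduct (2S,4R,6R,1″R) | C[C@@H]1C[C@@H](O[Si](C)(C)C(C)(C)C)C[C@@](C)([C@@H](O)COCc2ccccc2)C1=O | intermediate |
| 12 | bis-silyl ketone, precursor of the key step | C[C@@H]1C[C@@H](O[Si](C)(C)C(C)(C)C)C[C@@](C)([C@@H](O[Si](C)(C)C(C)(C)C)COCc2ccccc2)C1=O | intermediate |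
| 13 | Criegee adduct of 12 with mCPBA (C2 configuration open) | C[C@@H]1C[C@@H](O[Si](C)(C)C(C)(C)C)C[C@@](C)([C@@H](O[Si](C)(C)C(C)(C)C)COCc2ccccc2)C1(O)OOC(=O)c1cccc(Cl)c1 | intermediate (not isolated) |
| 14 | oxepanone (3R,5R,7S,1″S), product of the key step | C[C@@H]1C[C@@H](O[Si](C)(C)C(C)(C)C)C[C@@](C)([C@@H](O[Si](C)(C)C(C)(C)C)COCc2ccccc2)OC1=O | intermediate |
| 15 | 5-hydroxy oxepanone (O3′ still silylated) | C[C@@H]1C[C@@H](O)C[C@@](C)([C@@H](O[Si](C)(C)C(C)(C)C)COCc2ccccc2)OC1=O | intermediate (not isolated) |
| 16 | O3′-silyl butanolide | C[C@@H]1C[C@H](C[C@](C)(O)[C@@H](O[Si](C)(C)C(C)(C)C)COCc2ccccc2)OC1=O | intermediate (not isolated) |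
| 17 | dihydroxy butanolide (3R,5R,2′S,3′S) | C[C@@H]1C[C@H](C[C@](C)(O)[C@@H](O)COCc2ccccc2)OC1=O | intermediate |
| 18 | C2′/C3′ acetonide, benzyl ether | C[C@@H]1C[C@H](C[C@]2(C)OC(C)(C)O[C@H]2COCc3ccccc3)OC1=O | intermediate |
| 19 | C2′/C3′ acetonide, primary alcohol | C[C@@H]1C[C@H](C[C@]2(C)OC(C)(C)O[C@H]2CO)OC1=O | intermediate |
| 20 | daphnetin (7,8-dihydroxycoumarin) | Oc1ccc2ccc(=O)oc2c1O | starting material |
| 21 | 7-O-alkylated daphnetin acetonide | C[C@@H]1C[C@H](C[C@]2(C)OC(C)(C)O[C@H]2COc3ccc4ccc(=O)oc4c3O)OC1=O | intermediate |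
| 22 | CNP0130480.1, (3R,5R)-5-[(2S,3S)-2,3-dihydroxy-4-(8-hydroxy-2-oxo-2H-chromen-7-yloxy)-2-methylbutyl]-3-methyloxolan-2-one | C[C@@H]1C[C@H](C[C@](C)(O)[C@@H](O)COc2ccc3ccc(=O)oc3c2O)OC1=O | target |

Correction to the Product line of step 12: it reads "Product: 22 target CNP0130480.1".

Total step count: 12. Longest linear sequence: 12 steps (1 → 22); 2, 9 and 20 enter as purchased compounds.

**Steps most likely to fail**

1. **Step 7.** Addition of the peracid to a carbonyl flanked by a quaternary and a tertiary carbon may be slow. Long contact time would then allow acid-catalysed enolisation and loss of the C3 configuration. The fallback sets out from 12 and gives up C3 on purpose.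
   - Equilibration with DBU in toluene should give the strain-free C3 epimer of the ketone F1, in which the arm, the OTBS group and the C3 methyl are all equatorial.
   - F1 can be oxidised under forcing conditions (CF3CO3H, Na2HPO4) to the C3 epimer of the oxepanone F2.
   - Aqueous HF then gives the C3 epimer of the diol F3, and 2,2-dimethoxypropane/PPTS gives the C3 epimer of the acetonide F4.
   - LDA at −78 °C converts F4 into the lithium lactone enolate F5.
   - Kinetic protonation of F5 with a bulky phenol occurs on the face away from the C5 substituent. This places the methyl group cis and comes back to the route at 18.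

2. **Step 5.** The lithium transition state may discriminate poorly between the two aldehyde faces, and the addition may partly reverse before the quench. The fallback sets out from 8 and accepts the crude mixture of 11 and the C3′ epimer of the aldol F6.
   - Dess–Martin oxidation merges both into the β-diketone F7, which has no enolisable hydrogen between its carbonyls.
   - Corey–Bakshi–Shibata reduction with the (R)-oxazaborolidine and catecholborane then sets C3′ by reagent control, with the quaternary carbon as the large group and CH2OBn as the small one.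
   - The more hindered ring ketone should be left alone, and the sequence comes back at 11.

3. **Step 11.** Regiocontrol may be lost through reaction at 8-OH, or both phenolic oxygens may tie up the phosphonium reagent and lower the conversion. The fallback sets out from 19 and uses a coupling partner with a single phenol.
   - Purchased 7-hydroxy-2-oxo-2H-chromene-8-carbaldehyde F8 is coupled by Mitsunobu etherification to give the 8-formyl aryl ether F9.
   - Dakin-type Baeyer–Villiger oxidation with mCPBA turns the doubly ortho-oxygenated aldehyde into the 8-formyloxy aryl ether F10.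
   - Brief methanolysis (KHCO3, MeOH, 0 °C) releases the 8-OH and comes back at 21.

**Further compounds**
F1 | step 7 | (2S,4R,6S) C3 epimer of ketone 12 | C[C@H]1C[C@@H](O[Si](C)(C)C(C)(C)C)C[C@@](C)([C@@H](O[Si](C)(C)C(C)(C)C)COCc2ccccc2)C1=O
F2 | step 7 | (3S,5R,7S) C3 epimer of oxepanone 14 | C[C@H]1C[C@@H](O[Si](C)(C)C(C)(C)C)C[C@@](C)([C@@H](O[Si](C)(C)C(C)(C)C)COCc2ccccc2)OC1=O
F3 | step 7 | (3S,5R) C3 epimer of diol 17 | C[C@H]1C[C@H](C[C@](C)(O)[C@@H](O)COCc2ccccc2)OC1=O
F4 | step 7 | (3S,5R) C3 epimer of acetonide 18 | C[C@H]1C[C@H](C[C@]2(C)OC(C)(C)O[C@H]2COCc3ccccc3)OC1=O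
F5 | step 7 | lithium enolate of lactone F4 | CC1=C(O[Li])O[C@@H](C[C@]2(C)OC(C)(C)O[C@H]2COCc3ccccc3)C1
F6 | step 5 | C3′ epimer of aldol 11 | C[C@@H]1C[C@@H](O[Si](C)(C)C(C)(C)C)C[C@@](C)([C@H](O)COCc2ccccc2)C1=O
F7 | step 5 | β-diketone (2R,4R,6R)-2-(benzyloxyacetyl)-4-(tert-butyldimethylsilyloxy)-2,6-dimethylcyclohexanone | C[C@@H]1C[C@@H](O[Si](C)(C)C(C)(C)C)C[C@@](C)(C(=O)COCc2ccccc2)C1=O
F8 | step 11 | 7-hydroxy-2-oxo-2H-chromene-8-carbaldehyde (purchased) | O=Cc1c(O)ccc2ccc(=O)oc12
F9 | step 11 | 8-formyl aryl ether of 19 | C[C@@H]1C[C@H](C[C@]2(C)OC(C)(C)O[C@H]2COc3ccc4ccc(=O)oc4c3C=O)OC1=O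
F10 | step 11 | 8-formyloxy aryl ether of 19 | C[C@@H]1C[C@H](C[C@]2(C)OC(C)(C)O[C@H]2COc3ccc4ccc(=O)oc4c3OC=O)OC1=O
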